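7 ⇒ 6: the last operation only frees the phenol (aryl acetate aminolysis).
6 ⇒ 5: the 13(16),14-diene comes from the tertiary allylic acetate by Pd(0) 1,4-elimination.
5 ⇒ 2 + 3: the ester C19–O–C(=O) bond comes from acylation of the only primary hydroxyl, with 13-O-acetylation in the same flask.
2 ⇒ 1: key disconnection, the C19–O bond, made by site-selective hydroxylation of the axial 4β-methyl of (−)-sclareol; this also creates the C4 stereocentre.
Ring order: no ring is formed; the trans-decalin (rings A and B) with C5, C8, C9 and C10 is taken intact from 1.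

Assumption: the SMILES is read as 8α-hydroxylabda-13(16),14-dien-19-yl (E)-ferulate, normal labdane series with the core configuration of (−)-sclareol; the acyloxymethyl group is the axial 4β substituent (C19, cis to the C10 methyl, 4S).

**Step 1**
Reactants: 1 (−)-sclareol [(13R)-labd-14-ene-8α,13-diol]
Product: 2 19-hydroxysclareol [(4S,13R)-labd-14-ene-8α,13,19-triol; CH2OH axial, 4β]
Conditions: engineered P450-BM3 variant (E. coli lysate, ca. 0.2 mol%), NADP+ (cat.), GDH, D-glucose, air, KPi pH 8.0, 5% EtOH, hydroxypropyl-β-cyclodextrin, 25 °C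
Reagents that add atoms: dioxygen, O=O
Why: Proposed new method: a self-sufficient P450-BM3 variant is evolved from a parent with an enlarged pocket above the heme (the phenylalanine-to-alanine type that already hydroxylates sclareolide-type substrates at C3) by saturation mutagenesis of the hydrophobic residues that line the substrate channel around ring A and by introduction of a polar anchor at the channel mouth for the 8- and 13-hydroxyls, so that the side chain points to the channel mouth and ring A presents its β-face to the heme; compound I then abstracts hydrogen from the methyl that projects axially toward Fe=O (C19 rather than the equatorial C18 or the 3-CH2) and OH rebound forms the C19–O bond, the 4S centre arising from this choice between two diastereotopic methyls while the vinyl carbinol stays remote from iron; the closest known reaction type is enzymatic oxygen-rebound C–H hydroxylation of terpenoids (P450-BM3 at C3 of sclareolide-type substrates, fungal hydroxylation of sclareol at C3 and at the equatorial C18 methyl, P450 methyl hydroxylations of other terpenoids).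

**Step 2**
Reactants: 2 19-hydroxysclareol; 3 O-acetylferulic acid [(E)-3-(4-acetoxy-3-methoxyphenyl)prop-2-enoic acid]
Product: 5 (13R)-13-acetoxy-8α-hydroxylabd-14-en-19-yl (E)-3-(4-acetoxy-3-methoxyphenyl)prop-2-enoate, via diol ester 4 (not isolated)
Conditions: DCC, DMAP (cat.), CH2Cl2, 0 °C to rt; then Ac2O, Et3N, DMAP, rt
Reagents that add atoms: acetic anhydride, CC(=O)OC(C)=O
Why: Steglich esterification acylates only the primary 19-OH (both tertiary alcohols are inert to the cinnamoyl-pyridinium species), and the following DMAP-catalysed acetylation takes the acyclic allylic 13-OH in preference to the ring 8-OH, which is shielded by C9 and the axial C17 methyl; no stereocentre is touched.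

**Step 3**
Reactants: 5 (13R)-13-acetoxy-8α-hydroxylabd-14-en-19-yl (E)-3-(4-acetoxy-3-methoxyphenyl)prop-2-enoate
Product: 6 8α-hydroxylabda-13(16),14-dien-19-yl (E)-3-(4-acetoxy-3-methoxyphenyl)prop-2-enoate
Conditions: Pd(PPh3)4 (5 mol%), Et3N, 1,4-dioxane, 90 °C
Reagents that add atoms: none
Why: In this palladium-catalysed elimination of an allylic acetate (Tsuji–Trost ionisation, then 1,4-elimination), Pd(0) ionises only the tertiary allylic acetate and base-assisted proton loss from the most accessible C16 methyl of the π-allyl complex should favour the 2-substituted 1,3-diene (12-ene isomers removed on AgNO3–silica); C13 ceases to be a stereocentre and the ring centres, both esters and the free 8-OH are untouched.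

**Step 4**
Reactants: 6 8α-hydroxylabda-13(16),14-dien-19-yl (E)-3-(4-acetoxy-3-methoxyphenyl)prop-2-enoate
Product: 7 8α-hydroxylabda-13(16),14-dien-19-yl (E)-ferulate (target)
Conditions: pyrrolidine, CH2Cl2, 0 °C to rt
Reagents that add atoms: none
Why: Chemoselective aminolysis of the phenolic acetate frees the phenol, because the aryl ester is far more electrophilic than the hindered neopentyl cinnamate, and the diene, the (E)-alkene and all stereocentres are unaffected.

**Compound list**
1 | (−)-sclareol, (13R)-labd-14-ene-8α,13-diol | C=C[C@](C)(O)CC[C@@H]1[C@@]2(C)CCCC(C)(C)[C@@H]2CC[C@@]1(C)O | starting material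
2 | 19-hydroxysclareol, (4S,13R)-labd-14-ene-8α,13,19-triol (axial 4β-CH2OH) | C=C[C@](C)(O)CC[C@@H]1[C@@]2(C)CCC[C@](C)(CO)[C@@H]2CC[C@@]1(C)O | intermediate
3 | O-acetylferulic acid, (E)-3-(4-acetoxy-3-methoxyphenyl)prop-2-enoic acid | CC(=O)Oc1ccc(/C=C/C(=O)O)cc1OC | starting material
4 | (13R)-8α,13-dihydroxylabd-14-en-19-yl (E)-3-(4-acetoxy-3-methoxyphenyl)prop-2-enoate (not isolated) | C=C[C@](C)(O)CC[C@@H]1[C@@]2(C)CCC[C@](C)(COC(=O)/C=C/c3ccc(OC(C)=O)c(OC)c3)[C@@H]2CC[C@@]1(C)O | intermediate
5 | (13R)-13-acetoxy-8α-hydroxylabd-14-en-19-yl (E)-3-(4-acetoxy-3-methoxyphenyl)prop-2-enoate | C=C[C@](C)(OC(C)=O)CC[C@@H]1[C@@]2(C)CCC[C@](C)(COC(=O)/C=C/c3ccc(OC(C)=O)c(OC)c3)[C@@H]2CC[C@@]1(C)O | intermediate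
6 | 8α-hydroxylabda-13(16),14-dien-19-yl (E)-3-(4-acetoxy-3-methoxyphenyl)prop-2-enoate | C=CC(=C)CC[C@@H]1[C@@]2(C)CCC[C@](C)(COC(=O)/C=C/c3ccc(OC(C)=O)c(OC)c3)[C@@H]2CC[C@@]1(C)O | intermediate
7 | 8α-hydroxylabda-13(16),14-dien-19-yl (E)-ferulate (CNP0142252.1) | C=CC(=C)CC[C@@H]1[C@@]2(C)CCC[C@](C)(COC(=O)/C=C/c3ccc(O)c(OC)c3)[C@@H]2CC[C@@]1(C)O | target

**Total step count:** 4. **Longest linear sequence:** 4 steps (1 → 2 → 5 → 6 → 7).

**Three steps most likely to fail**

Step 1 (the proposed new hydroxylation) may give C3 or C18 oxidation instead of C19. The fallback uses known chemistry, sets out from 1 and comes back at 2, and walks the oxygen from the equatorial to the axial methyl. Sclareol 1 is incubated with a wild-type fungal culture of the kind known to hydroxylate it at C3 and at the equatorial methyl (Mucor plumbeus type), and 18-hydroxysclareol F1 is separated from the 3β-hydroxy isomer. Et2SiH2 with catalytic [Ir(cod)OMe]2 turns the primary alcohol into the diethyl(hydrido)silyl ether F2. Alcohol-directed iridium-catalysed γ-C–H silylation (Ir/3,4,7,8-tetramethylphenanthroline, norbornene, THF, 100 °C) closes it onto the geminal C19 methyl to give the spiro-oxasilolane F3. LiAlH4 opens the Si–O bond to the 19-(diethylsilyl) 18-alcohol F4, whose only primary hydroxyl is tosylated to the 18-tosylate F5. LiEt3BH reduces this to the 18-methyl 19-silane F6, and Tamao–Fleming oxidation (KF, KHCO3, H2O2) of the C–Si bond gives 2.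

Step 3 may give too much 12-ene isomer, or the 8-OH may close onto the π-allyl complex to give a cyclic ether. The fallback sets out from 4 (step 2 is stopped before the addition of Ac2O and 4 is isolated) and comes back at 6. It replaces palladium π-allyl chemistry by direct dehydration of the free allylic tertiary alcohol with Martin sulfurane (1.05 equiv, CH2Cl2, −78 to 0 °C), where the bulky fluoroalkoxide removes a methyl proton from the alkoxysulfonium intermediate. No new compound is made on this way (F0).

Step 2 may stall at the hindered axial neopentyl 19-OH (N-acylurea formation). The fallback sets out from 2 and comes back at 5, and builds the cinnamate C=C bond after the ester C–O bond. Meldrum's acid (toluene, 90 °C) converts the 19-OH into the malonic half-ester F7. Knoevenagel–Doebner condensation with vanillin (pyridine, cat. piperidine, 50 °C) gives the free-phenol ferulate F8 with loss of CO2. Ac2O/Et3N/DMAP then acetylates the phenol and the 13-OH to give 5.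

**Further compounds**
F1 | step 1 | 18-hydroxysclareol, (4R,13R)-labd-14-ene-8α,13,18-triol | C=C[C@](C)(O)CC[C@@H]1[C@@]2(C)CCC[C@@](C)(CO)[C@@H]2CC[C@@]1(C)O
F2 | step 1 | 18-O-(diethylsilyl)-18-hydroxysclareol | C=C[C@](C)(O)CC[C@@H]1[C@@]2(C)CCC[C@@](C)(CO[SiH](CC)CC)[C@@H]2CC[C@@]1(C)O
F3 | step 1 | sclareol 18-O,19-C-diethylsilylene spiro-oxasilolane | C=C[C@](C)(O)CC[C@@H]1[C@@]2(C)CCC[C@@]3(CO[Si](CC)(CC)C3)[C@@H]2CC[C@@]1(C)O
F4 | step 1 | 19-(diethylsilyl)-18-hydroxysclareol | C=C[C@](C)(O)CC[C@@H]1[C@@]2(C)CCC[C@@](C[SiH](CC)CC)(CO)[C@@H]2CC[C@@]1(C)O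
F5 | step 1 | 19-(diethylsilyl)-18-(p-toluenesulfonyloxy)sclareol | C=C[C@](C)(O)CC[C@@H]1[C@@]2(C)CCC[C@@](C[SiH](CC)CC)(COS(=O)(=O)c3ccc(C)cc3)[C@@H]2CC[C@@]1(C)O
F6 | step 1 | 19-(diethylsilyl)sclareol | C=C[C@](C)(O)CC[C@@H]1[C@@]2(C)CCC[C@@](C[SiH](CC)CC)(C)[C@@H]2CC[C@@]1(C)O
F7 | step 2 | 19-hydroxysclareol 19-(hydrogen malonate) | C=C[C@](C)(O)CC[C@@H]1[C@@]2(C)CCC[C@](C)(COC(=O)CC(=O)O)[C@@H]2CC[C@@]1(C)O
F8 | step 2 | (13R)-8α,13-dihydroxylabd-14-en-19-yl (E)-ferulate | C=C[C@](C)(O)CC[C@@H]1[C@@]2(C)CCC[C@](C)(COC(=O)/C=C/c3ccc(O)c(OC)c3)[C@@H]2CC[C@@]1(C)O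
F0 | step 3 | none | none
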